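**The questions.** Of the 4 questions below, take the yield of the south-east run first and turn it round: ask what would have to be true of its charge for that flask to stop short.

| flask | starting material | coupling partner | free catalyst | time |
|---|---|---|---|---|
| north-west | 1.00 M | 1.00 M | 0.0100 M |  |
| west | 1.00 M | 1.00 M | 0.0300 M |  |
| north-east | 1.50 M | 1.00 M | 0.0100 M |  |
| east | 1.00 M | 0.500 M | 0.0100 M |  |
| south-east | 3.00 M | 1.00 M | 0.0300 M | 160 min |

| north-west run: time / min | north-west run: [product] / M | west run: time / min | west run: [product] / M | north-east run: time / min | north-east run: [product] / M | east run: time / min | east run: [product] / M |
|---|---|---|---|---|---|---|---|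
| 20 | 0.278 | 20 | 0.649 | 20 | 0.380 | 20 | 0.235 |
| 40 | 0.446 | 40 | 0.848 | 40 | 0.589 | 40 | 0.371 |
| 60 | 0.544 | 60 | 0.939 | 60 | 0.737 | 60 | 0.443 |
| 80 | 0.616 | 80 | 0.967 | 80 | 0.841 | 80 | 0.491 |
| 100 | 0.663 | 100 | 0.984 | 100 | 0.902 | 100 | 0.492 |
| 120 | 0.705 | 120 | 0.994 | 120 | 0.941 | 120 | 0.496 |
| 140 | 0.723 | 140 | 0.999 | 140 | 0.976 | 140 | 0.496 |
| 160 | 0.755 | 160 | 0.998 | 160 | 0.995 | 160 | 0.508 |

(standard deviation of a reading: 0.005 M)

- Overall: starting material + coupling partner -> product, with free catalyst as catalyst.
- Constant volume, constant temperature.
- Readings of a species count what is bound in complexes too.
- "The second partner" is coupling partner.
- An order is taken over about fifteen percent of the charge, up and down.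

1. the exponent of [coupling partner] in the starting rate at the charge of the north-west run (at the point where two percent of the starting material have become product)
2. the exponent of [starting material] in the starting rate at the charge of the north-west run (at the point where two percent of the starting material have become product) (one fixed amount of product, the same in the runs compared)
3. product in the south-east run at 160 min, as a share of the starting material charged
4. which of these the readings show (the product ties up the catalyst / an uncatalysed path runs beside / nothing beyond the main steps / the second partner kills the catalyst / the second partner is lost in pairs)

**The ceiling.** In the south-east run the coupling partner, at 1.00 M, is less than the 3.00 M of starting material, so it is the limiting reagent and product cannot pass 33.3% of the starting material charged.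

**Failing catalyst.** Read the west run at 20 min against the north-west run at 60 min: catalyst charge times time is the same, yet the west run holds 0.649 M, more than the 0.544 M of the north-west run, so catalyst in the north-west run is being lost as time passes.

**Turnover demand.** Divide the 1.00 M of coupling partner by the 0.0300 M of free catalyst to get 33.3: this is the turnover demand D, the charge of the limiting reagent over the charge of catalyst, here the turnovers per catalyst charged that the south-east run must reach to use up its coupling partner. To stop short, the south-east run would need its catalyst to give out before 33.3 turnovers per catalyst charged. But by 160 min the north-west run had made 75.5 turnovers per catalyst charged and the north-east run 99.5, both more than D. The west run, with the partner and catalyst charges of the south-east run, read 0.998 M at that time. Raising the starting material from 1.00 M to 1.50 M at fixed partner and catalyst lifted product at 160 min from 0.755 M to 0.995 M, and the south-east run carries 3.00 M, so commit to the ceiling of 33.3%.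

**The forecast.** The forecast gives orders of 0.24 in coupling partner and 0.76 in starting material, names the second partner kills the catalyst, and, with the partner “consumed within about 30 min, before much catalyst dies”, puts the yield at 33.2%, less than the ceiling.

**The flask.** The south-east run gives 33.3% at 160 min; at the charge of the north-west run the orders are 0.25 in coupling partner and 0.72 in starting material, and the readings show that the second partner kills the catalyst.

    free catalyst + starting material → catalyst-substrate complex (2.862 /M/min)
    catalyst-substrate complex + coupling partner → loaded catalyst (7.500 /M/min)
    loaded catalyst → product + free catalyst (34.86 /min)
    free catalyst + coupling partner → spent catalyst + coupling partner (0.02862 /M/min)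

The conversion of free catalyst into spent catalyst moves the readings by 19 in units of the scatter, root mean square, and makes no difference to product in the south-east run at 160 min. That product comes to 33.3 turnovers per catalyst charged, against a D of 33.3. In the north-west run D is 100, more than the 75.5 turnovers reached at 160 min, where that run read 0.755 M.

The numbers in the tables were computed for an exercise, noise included.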